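**Retrosynthetic overview**
1. The enal comes from MnO2 oxidation of a (Z)-allylic alcohol, itself released by reductive opening of a bridged unsaturated lactone; the (E,E)-diene comes from a Julia–Kocienski union of a ring A sulfone with a ring B enal made by Wittig homologation.
2. The Z tetrasubstituted alkene is fixed by an intramolecular Horner–Wadsworth–Emmons reaction tethered through the ring B hydroxymethyl group (temporary seven-membered lactone).
3. Key step (step 6): a radical cascade on the bromomethylsilyl ether of an (S)-4-hydroxy-4-methyl-3-alkylcyclohexenone. A 5-exo closure makes the quaternary C–CH2 bond cis to the carbinol oxygen, then allyl transfer sets the neighbouring CH, so one stereocentre controls the other two.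
4. The enone comes from cyclohexane-1,3-dione (methylation, asymmetric enolate hydroxylation, Stork–Danheiser addition); ring A comes from 2-methylcyclohex-2-en-1-one (asymmetric conjugate addition/methylation, triflate carbonylation, deconjugative protonation).
5. Ring order: both carbocycles are already present in starting materials 1 (ring B) and 20 (ring A); the oxasilolane (step 6) and the bridged lactone (step 10) are temporary rings, opened in steps 7 and 22.

Assumption: ring B locants follow the target name (C1 alkylidene/keto carbon, C2 the CH carrying the three-carbon chain, C3 quaternary carbon, C4 carbinol carbon); for each chiral reagent or ligand the antipode meant is the one that gives the stated descriptor.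

**Route**

Step 1
Reactants: 1 cyclohexane-1,3-dione
Product: 2 3-ethoxycyclohex-2-en-1-one
Conditions: EtOH, TsOH (cat.), toluene, reflux, Dean–Stark
Reagents that add atoms: ethanol CCO
Why: Acid-catalysed enol etherification of a cyclic 1,3-diketone (vinylogous ester formation) is driven by azeotropic removal of water and creates no stereocentre.

Step 2
Reactants: 2 3-ethoxycyclohex-2-en-1-one
Product: 4 3-ethoxy-6-methylcyclohex-2-en-1-one (racemic), via lithium dienolate 3 (not isolated)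
Conditions: LiN(i-Pr)2, THF, −78 °C; MeI, −78 → 0 °C
Reagents that add atoms: iodomethane CI; lithium diisopropylamide [Li]N(C(C)C)C(C)C (Li in 3 only)
Why: Kinetic α′-deprotonation of the vinylogous ester and SN2 methylation (Stork–Danheiser enolate alkylation) give the racemic methyl compound, whose stereocentre is erased in the next enolisation.

Step 3
Reactants: 4 3-ethoxy-6-methylcyclohex-2-en-1-one (racemic)
Product: 6 (6S)-3-ethoxy-6-hydroxy-6-methylcyclohex-2-en-1-one, via sodium dienolate 5 (not isolated)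
Conditions: NaN(SiMe3)2, THF, −78 °C; (−)-[(8,8-dichlorocamphoryl)sulfonyl]oxaziridine, −78 °C; aq. NH4Cl
Reagents that add atoms: [(8,8-dichlorocamphoryl)sulfonyl]oxaziridine CC1(C)C2CCC13CS(=O)(=O)N4OC34C2(Cl)Cl; sodium bis(trimethylsilyl)amide [Na]N([Si](C)(C)C)[Si](C)(C)C (Na in 5 only)
Why: Davis asymmetric enolate hydroxylation oxidises one face of the planar tetrasubstituted dienolate under reagent control and sets the tertiary carbinol (later ring B C4, S), the sense being assigned by analogy with 2-methyl-1-tetralone enolates.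

Step 4
Reactants: 6 (6S)-3-ethoxy-6-hydroxy-6-methylcyclohex-2-en-1-one; 7 2-(2-bromoethyl)-1,3-dioxolane
Product: 10 (4S)-3-[2-(1,3-dioxolan-2-yl)ethyl]-4-hydroxy-4-methylcyclohex-2-en-1-one, via Grignard reagent 8 (not isolated), via carbinol adduct 9 (not isolated)
Conditions: 7 (3 equiv), Mg, THF, 30 °C; then 6, 0 °C → rt; then 1 M HCl, 0 °C, 15 min
Reagents that add atoms: magnesium [Mg] (in 8 only); water O (ring carbonyl oxygen of 10)
Why: In this Stork–Danheiser sequence the Grignard reagent (one equivalent is spent on the hydroxyl) adds 1,2 to the vinylogous ester carbonyl, and brief cold acid hydrolyses the enol ether and eliminates water to the transposed enone while the dioxolane and the carbinol stereocentre are untouched.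

Step 5
Reactants: 10 (4S)-3-[2-(1,3-dioxolan-2-yl)ethyl]-4-hydroxy-4-methylcyclohex-2-en-1-one
Product: 11 (4S)-4-{[(bromomethyl)dimethylsilyl]oxy}-3-[2-(1,3-dioxolan-2-yl)ethyl]-4-methylcyclohex-2-en-1-one
Conditions: BrCH2SiMe2Cl, imidazole, DMF, 0 °C → rt
Reagents that add atoms: (bromomethyl)chlorodimethylsilane C[Si](C)(Cl)CBr
Why: Silylation of the tertiary allylic alcohol installs the Stork bromomethylsilyl radical tether without touching the stereocentre.

Step 6
Reactants: 11 (4S)-4-{[(bromomethyl)dimethylsilyl]oxy}-3-[2-(1,3-dioxolan-2-yl)ethyl]-4-methylcyclohex-2-en-1-one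
Product: 12 (3aR,4S,7aS)-3a-[2-(1,3-dioxolan-2-yl)ethyl]-2,2,7a-trimethyl-4-(prop-2-en-1-yl)octahydro-1,2-benzoxasilol-5-one (cis-fused)
Conditions: Bu3SnCH2CH=CH2 (5 equiv), AIBN (0.2 equiv), benzene (0.03 M), 80 °C
Reagents that add atoms: allyltributylstannane C=CC[Sn](CCCC)(CCCC)CCCC
Why: In this Stork silicon-tethered radical cyclisation/Keck allyl-transfer cascade the α-silyl radical (from bromine abstraction by the tin radical) adds 5-exo to the enone β-carbon, so the new quaternary C–CH2 bond must lie cis to the tether oxygen; the α-keto radical is then expected to take the allyl group anti to the pseudoaxial side chain and the carbinol methyl, i.e. cis to the new CH2, which sets the adjacent CH.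

Step 7
Reactants: 12 (3aR,4S,7aS)-3a-[2-(1,3-dioxolan-2-yl)ethyl]-2,2,7a-trimethyl-4-(prop-2-en-1-yl)octahydro-1,2-benzoxasilol-5-one
Product: 14 (2S,3S,4S)-3-[2-(1,3-dioxolan-2-yl)ethyl]-4-hydroxy-3-(hydroxymethyl)-2-(3-hydroxypropyl)-4-methylcyclohexan-1-one, via alkylboronate 13 (not isolated)
Conditions: catecholborane, RhCl(PPh3)3 (2 mol%), THF, 0 °C → rt; then 30% H2O2, KF, KHCO3, MeOH, 40 °C
Reagents that add atoms: hydrogen peroxide OO; catecholborane B1Oc2ccccc2O1 (boron in 13 only)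
Why: Rhodium-catalysed hydroboration takes the terminal alkene (anti-Markovnikov) in preference to the ketone, and one basic peroxide treatment oxidises both the C–B bond and the cyclic alkoxysilane (Tamao–Fleming oxidation) with retention, so no stereocentre changes.

Step 8
Reactants: 14 (2S,3S,4S)-3-[2-(1,3-dioxolan-2-yl)ethyl]-4-hydroxy-3-(hydroxymethyl)-2-(3-hydroxypropyl)-4-methylcyclohexan-1-one
Product: 15 3-[(1S,2S,3S)-2-[2-(1,3-dioxolan-2-yl)ethyl]-3-hydroxy-2-(hydroxymethyl)-3-methyl-6-oxocyclohexyl]propyl 2,2-dimethylpropanoate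
Conditions: t-BuCOCl (1.1 equiv), pyridine, CH2Cl2, −20 °C
Reagents that add atoms: pivaloyl chloride CC(C)(C)C(=O)Cl
Why: Selective acylation works because the unhindered primary alcohol reacts much faster with the bulky acid chloride than the neopentyl primary and the tertiary alcohol.

Step 9
Reactants: 15 3-[(1S,2S,3S)-2-[2-(1,3-dioxolan-2-yl)ethyl]-3-hydroxy-2-(hydroxymethyl)-3-methyl-6-oxocyclohexyl]propyl 2,2-dimethylpropanoate
Product: 16 {(1S,2S,6S)-1-[2-(1,3-dioxolan-2-yl)ethyl]-2-{3-[(2,2-dimethylpropanoyl)oxy]propyl}-6-hydroxy-6-methyl-3-oxocyclohexyl}methyl 2-(diethoxyphosphoryl)propanoate (epimers at the phosphonate carbon)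
Conditions: (EtO)2P(O)CH(CH3)CO2H, DCC, DMAP (cat.), CH2Cl2, 0 °C → rt
Reagents that add atoms: 2-(diethoxyphosphoryl)propanoic acid CCOP(=O)(OCC)C(C)C(=O)O
Why: Steglich esterification acylates the remaining primary alcohol and not the tertiary one, and the stereocentre at the phosphonate carbon is destroyed in the next step.

Step 10
Reactants: 16 {(1S,2S,6S)-1-[2-(1,3-dioxolan-2-yl)ethyl]-2-{3-[(2,2-dimethylpropanoyl)oxy]propyl}-6-hydroxy-6-methyl-3-oxocyclohexyl}methyl 2-(diethoxyphosphoryl)propanoate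
Product: 17 3-{(1S,9S,10R)-1-[2-(1,3-dioxolan-2-yl)ethyl]-9-hydroxy-5,9-dimethyl-4-oxo-3-oxabicyclo[4.3.1]dec-5-en-10-yl}propyl 2,2-dimethylpropanoate
Conditions: LiCl, DBU, MeCN (0.005 M), rt → 50 °C
Reagents that add atoms: none
Why: In this intramolecular Horner–Wadsworth–Emmons olefination (Masamune–Roush conditions) the phosphonate is tethered through the C3 hydroxymethyl group, so the seven-membered lactone can only close with the ester carbon cis to ring carbon C2, which fixes the tetrasubstituted alkene in the required Z geometry.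

Step 11
Reactants: 17 3-{(1S,9S,10R)-1-[2-(1,3-dioxolan-2-yl)ethyl]-9-hydroxy-5,9-dimethyl-4-oxo-3-oxabicyclo[4.3.1]dec-5-en-10-yl}propyl 2,2-dimethylpropanoate
Product: 18 3-[(1S,9S,10R)-9-hydroxy-5,9-dimethyl-4-oxo-1-(3-oxopropyl)-3-oxabicyclo[4.3.1]dec-5-en-10-yl]propyl 2,2-dimethylpropanoate (in equilibrium with its six-membered lactol)
Conditions: PPTS, acetone/H2O (4:1), 50 °C
Reagents that add atoms: water O
Why: Mild acetal hydrolysis frees the aldehyde while lactone, pivalate and tertiary alcohol survive, and the reversible lactol with the tertiary hydroxyl does not block the next step.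

Step 12
Reactants: 18 3-[(1S,9S,10R)-9-hydroxy-5,9-dimethyl-4-oxo-1-(3-oxopropyl)-3-oxabicyclo[4.3.1]dec-5-en-10-yl]propyl 2,2-dimethylpropanoate
Product: 19 3-{(1S,9S,10R)-9-hydroxy-5,9-dimethyl-1-[(3E)-4-methyl-5-oxopent-3-en-1-yl]-4-oxo-3-oxabicyclo[4.3.1]dec-5-en-10-yl}propyl 2,2-dimethylpropanoate
Conditions: Ph3P=C(CH3)CHO (1.5 equiv), toluene, 90 °C
Reagents that add atoms: 2-(triphenylphosphoranylidene)propanal CC(C=O)=P(c1ccccc1)(c1ccccc1)c1ccccc1
Why: Wittig olefination with the stabilised formyl ylide opens the lactol and gives the (E)-2-methyl enal with high selectivity, and the less electrophilic product enal does not react again.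

Step 13
Reactants: 20 2-methylcyclohex-2-en-1-one
Product: 22 (3R)-2,2,3-trimethylcyclohexan-1-one, via magnesium enolate 21 (not isolated)
Conditions: MeMgBr, Cu(OTf)2 (3 mol%), chiral imidazolinium salt (NHC precursor, 4 mol%), Et2O, −30 °C; then MeI, DMPU, −30 °C → rt
Reagents that add atoms: methylmagnesium bromide C[Mg]Br; iodomethane CI
Why: Copper-catalysed asymmetric conjugate addition to the α-substituted enone sets the methyl-bearing stereocentre (3R) under ligand control, and the regiodefined magnesium enolate is C-methylated in the same flask to give the gem-dimethyl carbon.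

Step 14
Reactants: 22 (3R)-2,2,3-trimethylcyclohexan-1-one
Product: 24 (3R)-2,2,3,6-tetramethylcyclohexan-1-one (epimers at C6), via lithium enolate 23 (not isolated)
Conditions: LiN(i-Pr)2, THF, −78 °C; MeI, −78 → 0 °C
Reagents that add atoms: iodomethane CI; lithium diisopropylamide [Li]N(C(C)C)C(C)C (Li in 23 only)
Why: Kinetic enolate alkylation can only occur on the CH2 flank, and the configuration of the new centre is irrelevant because that carbon becomes sp2 in the next step.

Step 15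
Reactants: 24 (3R)-2,2,3,6-tetramethylcyclohexan-1-one
Product: 26 (5R)-2,5,6,6-tetramethylcyclohex-1-en-1-yl trifluoromethanesulfonate, via potassium enolate 25 (not isolated)
Conditions: KN(SiMe3)2, THF, −78 → 0 °C; PhNTf2; aq. NH4Cl
Reagents that add atoms: N-phenylbis(trifluoromethanesulfonimide) O=S(=O)(N(c1ccccc1)S(=O)(=O)C(F)(F)F)C(F)(F)F; potassium bis(trimethylsilyl)amide [K]N([Si](C)(C)C)[Si](C)(C)C (K in 25 only)
Why: Enolate O-triflation is regiospecific because only one α-hydrogen exists, giving the tetrasubstituted vinyl triflate.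

Step 16
Reactants: 26 (5R)-2,5,6,6-tetramethylcyclohex-1-en-1-yl trifluoromethanesulfonate
Product: 27 methyl (5R)-2,5,6,6-tetramethylcyclohex-1-ene-1-carboxylate
Conditions: CO (1 atm), Pd(OAc)2 (5 mol%), PPh3 (10 mol%), Et3N, MeOH/DMF, 60 °C
Reagents that add atoms: carbon monoxide [C-]#[O+]; methanol CO
Why: Palladium-catalysed methoxycarbonylation of the vinyl triflate installs the future side-chain carbon on the ring.

Step 17
Reactants: 27 methyl (5R)-2,5,6,6-tetramethylcyclohex-1-ene-1-carboxylate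
Product: 29 methyl (1S,3R)-2,2,3-trimethyl-6-methylidenecyclohexane-1-carboxylate, via lithium dienolate 28 (not isolated)
Conditions: LiN(i-Pr)2, THF/HMPA, −78 °C; AcOH, −78 °C
Reagents that add atoms: lithium diisopropylamide [Li]N(C(C)C)C(C)C (Li in 28 only)
Why: In this deconjugative protonation, ester-directed γ-deprotonation of the cis methyl gives the exocyclic dienolate, and kinetic α-protonation anti to the pseudoaxial methyl of the neighbouring quaternary carbon puts the ester cis to the C3 methyl (1S, also the diequatorial isomer) and leaves the exocyclic methylene.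

Step 18
Reactants: 29 methyl (1S,3R)-2,2,3-trimethyl-6-methylidenecyclohexane-1-carboxylate
Product: 30 [(1S,3R)-2,2,3-trimethyl-6-methylidenecyclohexyl]methanol
Conditions: LiAlH4, Et2O, 0 °C
Reagents that add atoms: none
Why: Hydride reduction of the ester is faster than enolisation at 0 °C, so the α-stereocentre is kept.

Step 19
Reactants: 30 [(1S,3R)-2,2,3-trimethyl-6-methylidenecyclohexyl]methanol
Product: 31 1-phenyl-5-({[(1S,3R)-2,2,3-trimethyl-6-methylidenecyclohexyl]methyl}sulfanyl)-1H-tetrazole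
Conditions: 1-phenyl-1H-tetrazole-5-thiol, PPh3, DIAD, THF, 0 °C → rt
Reagents that add atoms: 1-phenyl-1H-tetrazole-5-thiol Sc1nnnn1-c1ccccc1
Why: Mitsunobu thioetherification takes place at the primary carbon, so no stereocentre is involved.

Step 20
Reactants: 31 1-phenyl-5-({[(1S,3R)-2,2,3-trimethyl-6-methylidenecyclohexyl]methyl}sulfanyl)-1H-tetrazole
Product: 32 1-phenyl-5-({[(1S,3R)-2,2,3-trimethyl-6-methylidenecyclohexyl]methyl}sulfonyl)-1H-tetrazole
Conditions: 30% H2O2, (NH4)6Mo7O24·4H2O (10 mol%), EtOH, 0 °C → rt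
Reagents that add atoms: hydrogen peroxide OO
Why: Molybdate-catalysed peroxide oxidation of sulfide to sulfone is chemoselective over the unactivated 1,1-disubstituted alkene.

Step 21
Reactants: 32 1-phenyl-5-({[(1S,3R)-2,2,3-trimethyl-6-methylidenecyclohexyl]methyl}sulfonyl)-1H-tetrazole; 19 3-{(1S,9S,10R)-9-hydroxy-5,9-dimethyl-1-[(3E)-4-methyl-5-oxopent-3-en-1-yl]-4-oxo-3-oxabicyclo[4.3.1]dec-5-en-10-yl}propyl 2,2-dimethylpropanoate
Product: 34 3-{(1S,9S,10R)-9-hydroxy-5,9-dimethyl-1-{(3E,5E)-4-methyl-6-[(1S,3R)-2,2,3-trimethyl-6-methylidenecyclohexyl]hexa-3,5-dien-1-yl}-4-oxo-3-oxabicyclo[4.3.1]dec-5-en-10-yl}propyl 2,2-dimethylpropanoate, via potassium sulfonyl carbanion 33 (not isolated)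
Conditions: 32 (1.2 equiv), KN(SiMe3)2 (1.15 equiv), DME, −78 °C; then 19, −78 °C → rt; aq. NH4Cl
Reagents that add atoms: potassium bis(trimethylsilyl)amide [K]N([Si](C)(C)C)[Si](C)(C)C (K in 33 only)
Why: In this Julia–Kocienski olefination the preformed sulfonyl carbanion adds to the enal faster than it touches lactone, pivalate or tertiary alcohol, and Smiles rearrangement/elimination gives the new disubstituted alkene E, completing the (E,E)-diene without affecting any stereocentre.

Step 22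
Reactants: 34 3-{(1S,9S,10R)-9-hydroxy-5,9-dimethyl-1-{(3E,5E)-4-methyl-6-[(1S,3R)-2,2,3-trimethyl-6-methylidenecyclohexyl]hexa-3,5-dien-1-yl}-4-oxo-3-oxabicyclo[4.3.1]dec-5-en-10-yl}propyl 2,2-dimethylpropanoate
Product: 35 (2Z)-2-[(2R,3S,4S)-4-hydroxy-3-(hydroxymethyl)-2-(3-hydroxypropyl)-4-methyl-3-{(3E,5E)-4-methyl-6-[(1S,3R)-2,2,3-trimethyl-6-methylidenecyclohexyl]hexa-3,5-dien-1-yl}cyclohexylidene]propan-1-ol
Conditions: i-Bu2AlH (8 equiv), CH2Cl2, −78 → 0 °C; aq. KNaC4H4O6 (tartrate) work-up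
Reagents that add atoms: none
Why: Exhaustive hydride reduction opens the unsaturated lactone by 1,2-reduction to the (Z)-allylic alcohol plus the hydroxymethyl group and cleaves the pivalate, with alkene geometries and stereocentres untouched.

Step 23
Reactants: 35 (2Z)-2-[(2R,3S,4S)-4-hydroxy-3-(hydroxymethyl)-2-(3-hydroxypropyl)-4-methyl-3-{(3E,5E)-4-methyl-6-[(1S,3R)-2,2,3-trimethyl-6-methylidenecyclohexyl]hexa-3,5-dien-1-yl}cyclohexylidene]propan-1-ol
Product: 36 (2Z)-2-[(2R,3S,4S)-4-hydroxy-3-(hydroxymethyl)-2-(3-hydroxypropyl)-4-methyl-3-{(3E,5E)-4-methyl-6-[(1S,3R)-2,2,3-trimethyl-6-methylidenecyclohexyl]hexa-3,5-dien-1-yl}cyclohexylidene]propanal (CNP0149035.2)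
Conditions: MnO2 (20 equiv), CH2Cl2, rt
Reagents that add atoms: none
Why: MnO2 oxidises only the allylic primary alcohol to the enal (chemoselective allylic oxidation), leaving the two saturated primary alcohols, the tertiary alcohol and the diene.

**Compound list**
1 | cyclohexane-1,3-dione | O=C1CCCC(=O)C1 | starting material
2 | 3-ethoxycyclohex-2-en-1-one | CCOC1=CC(=O)CCC1 | intermediate
3 | lithium 5-ethoxycyclohexa-1,5-dien-1-olate | CCOC1=CC(O[Li])=CCC1 | intermediate
4 | 3-ethoxy-6-methylcyclohex-2-en-1-one (racemic) | CCOC1=CC(=O)C(C)CC1 | intermediate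
5 | sodium 5-ethoxy-2-methylcyclohexa-1,5-dien-1-olate | CCOC1=CC(O[Na])=C(C)CC1 | intermediate
6 | (6S)-3-ethoxy-6-hydroxy-6-methylcyclohex-2-en-1-one | O=C1C=C(OCC)CC[C@]1(C)O | intermediate
7 | 2-(2-bromoethyl)-1,3-dioxolane | BrCCC1OCCO1 | starting material
8 | [2-(1,3-dioxolan-2-yl)ethyl]magnesium bromide | Br[Mg]CCC1OCCO1 | intermediate
9 | (6S)-1-[2-(1,3-dioxolan-2-yl)ethyl]-3-ethoxy-6-methylcyclohex-2-ene-1,6-diol (C1 epimers; present as its magnesium alkoxide, drawn as the diol) | CCOC1=CC(O)(CCC2OCCO2)[C@@](C)(O)CC1 | intermediate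
10 | (4S)-3-[2-(1,3-dioxolan-2-yl)ethyl]-4-hydroxy-4-methylcyclohex-2-en-1-one | O=C1CC[C@](C)(O)C(CCC2OCCO2)=C1 | intermediate
11 | (4S)-4-{[(bromomethyl)dimethylsilyl]oxy}-3-[2-(1,3-dioxolan-2-yl)ethyl]-4-methylcyclohex-2-en-1-one | O=C1CC[C@](C)(O[Si](C)(C)CBr)C(CCC2OCCO2)=C1 | intermediate
12 | (3aR,4S,7aS)-3a-[2-(1,3-dioxolan-2-yl)ethyl]-2,2,7a-trimethyl-4-(prop-2-en-1-yl)octahydro-1,2-benzoxasilol-5-one | C1(OCCO1)CC[C@@]2(C[Si](C)(C)O3)[C@H](CC=C)C(=O)CC[C@@]23C | intermediate
13 | (3aR,4S,7aS)-4-[3-(1,3,2-benzodioxaborol-2-yl)propyl]-3a-[2-(1,3-dioxolan-2-yl)ethyl]-2,2,7a-trimethyloctahydro-1,2-benzoxasilol-5-one | C1(OCCO1)CC[C@@]2(C[Si](C)(C)O3)[C@H](CCCB4Oc5ccccc5O4)C(=O)CC[C@@]23C | intermediate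
14 | (2S,3S,4S)-3-[2-(1,3-dioxolan-2-yl)ethyl]-4-hydroxy-3-(hydroxymethyl)-2-(3-hydroxypropyl)-4-methylcyclohexan-1-one | C1(OCCO1)CC[C@@]2(CO)[C@H](CCCO)C(=O)CC[C@]2(C)O | intermediate
15 | 3-[(1S,2S,3S)-2-[2-(1,3-dioxolan-2-yl)ethyl]-3-hydroxy-2-(hydroxymethyl)-3-methyl-6-oxocyclohexyl]propyl 2,2-dimethylpropanoate | C1(OCCO1)CC[C@@]2(CO)[C@H](CCCOC(=O)C(C)(C)C)C(=O)CC[C@]2(C)O | intermediate
16 | {(1S,2S,6S)-1-[2-(1,3-dioxolan-2-yl)ethyl]-2-{3-[(2,2-dimethylpropanoyl)oxy]propyl}-6-hydroxy-6-methyl-3-oxocyclohexyl}methyl 2-(diethoxyphosphoryl)propanoate | C1(OCCO1)CC[C@@]2(COC(=O)C(C)P(=O)(OCC)OCC)[C@H](CCCOC(=O)C(C)(C)C)C(=O)CC[C@]2(C)O | intermediate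
17 | 3-{(1S,9S,10R)-1-[2-(1,3-dioxolan-2-yl)ethyl]-9-hydroxy-5,9-dimethyl-4-oxo-3-oxabicyclo[4.3.1]dec-5-en-10-yl}propyl 2,2-dimethylpropanoate | C1(OCCO1)CC[C@@]2(C3)[C@H](CCCOC(=O)C(C)(C)C)/C(=C(/C)C(=O)O3)CC[C@]2(C)O | intermediate
18 | 3-[(1S,9S,10R)-9-hydroxy-5,9-dimethyl-4-oxo-1-(3-oxopropyl)-3-oxabicyclo[4.3.1]dec-5-en-10-yl]propyl 2,2-dimethylpropanoate | O=CCC[C@@]1(C2)[C@H](CCCOC(=O)C(C)(C)C)/C(=C(/C)C(=O)O2)CC[C@]1(C)O | intermediate
19 | 3-{(1S,9S,10R)-9-hydroxy-5,9-dimethyl-1-[(3E)-4-methyl-5-oxopent-3-en-1-yl]-4-oxo-3-oxabicyclo[4.3.1]dec-5-en-10-yl}propyl 2,2-dimethylpropanoate | O=C/C(C)=C/CC[C@@]1(C2)[C@H](CCCOC(=O)C(C)(C)C)/C(=C(/C)C(=O)O2)CC[C@]1(C)O | intermediate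
20 | 2-methylcyclohex-2-en-1-one | CC1=CCCCC1=O | starting material
21 | bromomagnesium (3R)-2,3-dimethylcyclohex-1-en-1-olate | Br[Mg]OC1=C(C)[C@H](C)CCC1 | intermediate
22 | (3R)-2,2,3-trimethylcyclohexan-1-one | O=C1C(C)(C)[C@H](C)CCC1 | intermediate
23 | lithium (5R)-5,6,6-trimethylcyclohex-1-en-1-olate | [Li]OC1=CCC[C@@H](C)C1(C)C | intermediate
24 | (3R)-2,2,3,6-tetramethylcyclohexan-1-one (C6 epimers) | CC1CC[C@@H](C)C(C)(C)C1=O | intermediate
25 | potassium (5R)-2,5,6,6-tetramethylcyclohex-1-en-1-olate | [K]OC1=C(C)CC[C@@H](C)C1(C)C | intermediate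
26 | (5R)-2,5,6,6-tetramethylcyclohex-1-en-1-yl trifluoromethanesulfonate | CC1=C(OS(=O)(=O)C(F)(F)F)C(C)(C)[C@H](C)CC1 | intermediate
27 | methyl (5R)-2,5,6,6-tetramethylcyclohex-1-ene-1-carboxylate | CC1=C(C(=O)OC)C(C)(C)[C@H](C)CC1 | intermediate
28 | lithium methoxy[(3R)-2,2,3-trimethyl-6-methylidenecyclohexylidene]methanolate | [Li]OC(OC)=C1C(=C)CC[C@@H](C)C1(C)C | intermediate
29 | methyl (1S,3R)-2,2,3-trimethyl-6-methylidenecyclohexane-1-carboxylate | C=C1CC[C@@H](C)C(C)(C)[C@H]1C(=O)OC | intermediate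
30 | [(1S,3R)-2,2,3-trimethyl-6-methylidenecyclohexyl]methanol | C=C1CC[C@@H](C)C(C)(C)[C@H]1CO | intermediate
31 | 1-phenyl-5-({[(1S,3R)-2,2,3-trimethyl-6-methylidenecyclohexyl]methyl}sulfanyl)-1H-tetrazole | C=C1CC[C@@H](C)C(C)(C)[C@H]1CSc1nnnn1-c1ccccc1 | intermediate
32 | 1-phenyl-5-({[(1S,3R)-2,2,3-trimethyl-6-methylidenecyclohexyl]methyl}sulfonyl)-1H-tetrazole | C=C1CC[C@@H](C)C(C)(C)[C@H]1CS(=O)(=O)c1nnnn1-c1ccccc1 | intermediate
33 | potassium salt of the α-sulfonyl carbanion of 32 | C=C1CC[C@@H](C)C(C)(C)[C@H]1[CH-]S(=O)(=O)c1nnnn1-c1ccccc1.[K+] | intermediate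
34 | 3-{(1S,9S,10R)-9-hydroxy-5,9-dimethyl-1-{(3E,5E)-4-methyl-6-[(1S,3R)-2,2,3-trimethyl-6-methylidenecyclohexyl]hexa-3,5-dien-1-yl}-4-oxo-3-oxabicyclo[4.3.1]dec-5-en-10-yl}propyl 2,2-dimethylpropanoate | C=C1CC[C@@H](C)C(C)(C)[C@H]1/C=C/C(C)=C/CC[C@@]1(C2)[C@H](CCCOC(=O)C(C)(C)C)/C(=C(/C)C(=O)O2)CC[C@]1(C)O | intermediate
35 | (2Z)-2-[(2R,3S,4S)-4-hydroxy-3-(hydroxymethyl)-2-(3-hydroxypropyl)-4-methyl-3-{(3E,5E)-4-methyl-6-[(1S,3R)-2,2,3-trimethyl-6-methylidenecyclohexyl]hexa-3,5-dien-1-yl}cyclohexylidene]propan-1-ol | C=C1CC[C@@H](C)C(C)(C)[C@H]1/C=C/C(C)=C/CC[C@@]1(CO)[C@H](CCCO)/C(=C(/C)CO)CC[C@]1(C)O | intermediate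
36 | (2Z)-2-[(2R,3S,4S)-4-hydroxy-3-(hydroxymethyl)-2-(3-hydroxypropyl)-4-methyl-3-{(3E,5E)-4-methyl-6-[(1S,3R)-2,2,3-trimethyl-6-methylidenecyclohexyl]hexa-3,5-dien-1-yl}cyclohexylidene]propanal | C=C1CC[C@@H](C)C(C)(C)[C@H]1/C=C/C(C)=C/CC[C@@]1(CO)[C@H](CCCO)/C(=C(/C)C=O)CC[C@]1(C)O | target

**Count and risks**
Total step count: 23 (ring B line steps 1–12, ring A line steps 13–20, union and endgame steps 21–23).
Longest linear sequence: 15 steps (steps 1–12, then 21–23).

The three steps most likely to fail: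

Step 3. Reagent-controlled hydroxylation of a tetrasubstituted dienolate may give modest enantiomeric excess. The fallback sets out from 4 and comes back at 6. Compound 4 is converted with LiN(i-Pr)2 and t-BuMe2SiOTf into the isolated silyl dienol ether 2-[(tert-butyldimethylsilyl)oxy]-4-ethoxy-1-methylcyclohexa-1,3-diene F1. Its silyloxy-substituted double bond is then epoxidised under catalyst control (Shi fructose-derived ketone, KHSO5, buffered MeCN/H2O, 0 °C; an asymmetric Rubottom oxidation of a neutral enol ether instead of oxidation of a metal enolate). The epoxide collapses with loss of the silyl group to 6.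

Step 6. The hindered α-keto radical may be quenched before allyl transfer, or may take the allyl group on the other face. The fallback sets out from 10 and comes back at 12, and it inverts the order of the two events. Compound 10 is α-iodinated (I2, pyridine, CH2Cl2) to (4S)-3-[2-(1,3-dioxolan-2-yl)ethyl]-4-hydroxy-2-iodo-4-methylcyclohex-2-en-1-one F2. Stille coupling with allyltributylstannane (Pd2(dba)3, AsPh3, CuI, DMF) gives (4S)-3-[2-(1,3-dioxolan-2-yl)ethyl]-4-hydroxy-4-methyl-2-(prop-2-en-1-yl)cyclohex-2-en-1-one F3. Silylation as in step 5 gives (4S)-4-{[(bromomethyl)dimethylsilyl]oxy}-3-[2-(1,3-dioxolan-2-yl)ethyl]-4-methyl-2-(prop-2-en-1-yl)cyclohex-2-en-1-one F4. Cyclisation of F4 with Bu3SnH/AIBN forms the quaternary centre as before, and the tertiary α-keto radical is now quenched by fast hydrogen transfer on the face the allyl reagent would have used. A wrong-face allylation in step 6 is thereby turned into the required configuration, giving 12. This fallback does not help if allylation is on the correct face but merely inefficient.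

Step 10. Seven-membered ring closure onto a hindered α-branched ketone may be slow, and the base may epimerise the adjacent CH. The fallback sets out from 15 and comes back at 17, and it uses metathesis instead of a carbanion. Ketone 15 is methylenated (Cp2TiMe2, toluene, 65 °C) to 3-[(1R,2S,3S)-2-[2-(1,3-dioxolan-2-yl)ethyl]-3-hydroxy-2-(hydroxymethyl)-3-methyl-6-methylidenecyclohexyl]propyl 2,2-dimethylpropanoate F5. The neopentyl alcohol is acylated with methacryloyl chloride (Et3N, DMAP) to the corresponding 2-methylprop-2-enoate F6. Ring-closing metathesis (second-generation Hoveyda–Grubbs catalyst, toluene, 110 °C) then closes the same lactone, the ring again enforcing the Z alkene, to give 17.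

Further compounds
F1 | step 3 | 2-[(tert-butyldimethylsilyl)oxy]-4-ethoxy-1-methylcyclohexa-1,3-diene | CCOC1=CC(O[Si](C)(C)C(C)(C)C)=C(C)CC1
F2 | step 6 | (4S)-3-[2-(1,3-dioxolan-2-yl)ethyl]-4-hydroxy-2-iodo-4-methylcyclohex-2-en-1-one | O=C1CC[C@](C)(O)C(CCC2OCCO2)=C1I
F3 | step 6 | (4S)-3-[2-(1,3-dioxolan-2-yl)ethyl]-4-hydroxy-4-methyl-2-(prop-2-en-1-yl)cyclohex-2-en-1-one | O=C1CC[C@](C)(O)C(CCC2OCCO2)=C1CC=C
F4 | step 6 | (4S)-4-{[(bromomethyl)dimethylsilyl]oxy}-3-[2-(1,3-dioxolan-2-yl)ethyl]-4-methyl-2-(prop-2-en-1-yl)cyclohex-2-en-1-one | O=C1CC[C@](C)(O[Si](C)(C)CBr)C(CCC2OCCO2)=C1CC=C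
F5 | step 10 | 3-[(1R,2S,3S)-2-[2-(1,3-dioxolan-2-yl)ethyl]-3-hydroxy-2-(hydroxymethyl)-3-methyl-6-methylidenecyclohexyl]propyl 2,2-dimethylpropanoate | C1(OCCO1)CC[C@@]2(CO)[C@H](CCCOC(=O)C(C)(C)C)C(=C)CC[C@]2(C)O
F6 | step 10 | {(1S,2R,6S)-1-[2-(1,3-dioxolan-2-yl)ethyl]-2-{3-[(2,2-dimethylpropanoyl)oxy]propyl}-6-hydroxy-6-methyl-3-methylidenecyclohexyl}methyl 2-methylprop-2-enoate | C1(OCCO1)CC[C@@]2(COC(=O)C(C)=C)[C@H](CCCOC(=O)C(C)(C)C)C(=C)CC[C@]2(C)O
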